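**Plan**

Cuts, in retrosynthetic order: (1) C6 of ring A to the ketone carbon; (2) O1–C8a of the dihydropyran ring C; (3) the two C2–CH3 bonds; (4) C4–C3, the benzylic CH2 to the stereocentre.
Enabling feature: in the Z form, the ketone carbon, Cα, Cβ, C1 and C2 of ring B and the oxygen on C2 are the six atoms of the pyranone ring of 7-hydroxycoumarin. The whole 2,4-dihydroxycinnamoyl half is therefore delivered as that cheap lactone, with its own ring-B phenoxide as leaving group. The acceptor carbon C6 of ring A lies between O5 and O7 and can be lithiated there.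
Forward: ring A is bought and made into a benzylic bromide, and the chain is joined by enolate alkylation. The ester becomes CMe2OH, and ring C closes by palladium-catalysed aryl C–O coupling. C6-lithiation and opening of the coumarin ring bring in ring B and the enone, and both MOM groups leave last.
Stereochemistry: C3 (R) comes from an Evans alkylation with (S)-4-benzyl-2-oxazolidinone, and no later step forms a cation next to it. The E alkene is the thermodynamic result of phenoxide-assisted Z to E equilibration.

Key step: step 12

Assumption: chroman numbering (O1, C2, C3, C4, C4a, C5 to C8, C8a) is used for rings A and C, ring B is the resorcinol ring, and 5-methylhex-4-enoic acid is taken as commercially available.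

**Route**

Step 1
Reactants: 1 1-bromo-3,5-dimethoxybenzene
Product: 3 2-bromo-4,6-dimethoxybenzaldehyde, via aryl iminium salt 2 (not isolated)
Conditions: POCl3, DMF, 0 to 90 °C; then ice-water
Reagents that add atoms: N,N-dimethylformamide CN(C)C=O; water O
Why: Vilsmeier–Haack formylation: the chloroiminium ion made from DMF and POCl3 attacks the ring carbon that is para to one methoxy group and ortho to the other (two equivalent sites), which is favoured over the crowded site between the two methoxy groups, and water then hydrolyses iminium salt 2 to the aldehyde.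

Step 2
Reactants: 3 2-bromo-4,6-dimethoxybenzaldehyde
Product: 4 2-bromo-6-hydroxy-4-methoxybenzaldehyde
Conditions: BCl3 (1.2 equiv), CH2Cl2, −78 to 0 °C; then H2O
Reagents that add atoms: none
Why: Chelation-controlled Lewis-acid demethylation: BCl3 is held in a six-membered chelate by the aldehyde oxygen and the ortho methoxy oxygen, so that only this methyl group is lost while the para methoxy group and the C–Br bond stay.

Step 3
Reactants: 4 2-bromo-6-hydroxy-4-methoxybenzaldehyde
Product: 5 2-bromo-4-methoxy-6-(methoxymethoxy)benzaldehyde
Conditions: MOMCl, i-Pr2NEt, CH2Cl2, 0 °C to rt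
Reagents that add atoms: chloromethyl methyl ether COCCl
Why: O-Alkylation of the phenol with an α-chloro ether (MOM protection), which installs an acetal that survives bases, hydride, Grignard reagent and palladium catalysis, later directs the lithiation and leaves under mild acid.

Step 4
Reactants: 5 2-bromo-4-methoxy-6-(methoxymethoxy)benzaldehyde
Product: 6 [2-bromo-4-methoxy-6-(methoxymethoxy)phenyl]methanol
Conditions: NaBH4, MeOH, 0 °C
Reagents that add atoms: none
Why: Borohydride reduction of an aromatic aldehyde, which leaves the aryl bromide and the acetal untouched.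

Step 5
Reactants: 6 [2-bromo-4-methoxy-6-(methoxymethoxy)phenyl]methanol
Product: 7 1-bromo-2-(bromomethyl)-5-methoxy-3-(methoxymethoxy)benzene
Conditions: CBr4, PPh3, CH2Cl2, 0 °C
Reagents that add atoms: tetrabromomethane BrC(Br)(Br)Br
Why: Appel reaction, whose neutral conditions turn the electron-rich benzylic alcohol into the bromide by SN2 displacement of the oxyphosphonium group without harm to the acid-labile MOM group, the bromide being used at once.

Step 6
Reactants: 8 5-methylhex-4-enoic acid; 9 (S)-4-benzyl-1,3-oxazolidin-2-one
Product: 11 (S)-4-benzyl-3-(5-methylhex-4-enoyl)-1,3-oxazolidin-2-one, via mixed pivalic anhydride 10 (not isolated)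
Conditions: t-BuCOCl, Et3N, THF, −20 °C; then LiCl, 9, −20 °C to rt
Reagents that add atoms: none
Why: N-Acylation of the oxazolidinone through the mixed pivalic anhydride 10 (LiCl/Et3N variant), in which the bulky tert-butyl group steers attack to the wanted carbonyl group and the stereocentre of the auxiliary is not involved.

Step 7
Reactants: 11 (S)-4-benzyl-3-(5-methylhex-4-enoyl)-1,3-oxazolidin-2-one; 7 1-bromo-2-(bromomethyl)-5-methoxy-3-(methoxymethoxy)benzene
Product: 13 (4S)-4-benzyl-3-[(2R)-2-{[2-bromo-4-methoxy-6-(methoxymethoxy)phenyl]methyl}-5-methylhex-4-enoyl]-1,3-oxazolidin-2-one, via sodium Z-enolate 12 (not isolated)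
Conditions: NaN(SiMe3)2, THF, −78 °C; then 7, −78 to −20 °C
Reagents that add atoms: none
Why: Evans asymmetric alkylation: the sodium-chelated Z-enolate 12 is shielded on one face by the C4 benzyl group of the (S)-auxiliary, so the reactive benzylic bromide enters from the opposite face and sets the new stereocentre as R (the later C3), any minor diastereomer being removable by chromatography.

Step 8
Reactants: 13 the alkylated imide
Product: 14 benzyl (2R)-2-{[2-bromo-4-methoxy-6-(methoxymethoxy)phenyl]methyl}-5-methylhex-4-enoate
Conditions: BnOH, n-BuLi (premixed), THF, 0 °C; then aq NH4Cl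
Reagents that add atoms: benzyl alcohol OCc1ccccc1
Why: Transesterification of the imide with lithium benzyl oxide, which attacks the more electrophilic exocyclic carbonyl group, frees the auxiliary for re-use and is too weakly basic at 0 °C to epimerise the α-stereocentre.

Step 9
Reactants: 14 the benzyl ester
Product: 16 (3R)-3-{[2-bromo-4-methoxy-6-(methoxymethoxy)phenyl]methyl}-2,6-dimethylhept-5-en-2-ol, via methyl ketone 15 (not isolated)
Conditions: MeMgBr (excess), THF, 0 °C to rt; then aq NH4Cl
Reagents that add atoms: methylmagnesium bromide C[Mg]Br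
Why: Double Grignard addition to an ester through ketone 15, in which addition of the small methyl nucleophile outruns enolisation so that the adjacent stereocentre is kept, and the aryl bromide does not exchange with MeMgBr.

Step 10
Reactants: 16 the bromoaryl tertiary alcohol
Product: 17 (3R)-7-methoxy-5-(methoxymethoxy)-2,2-dimethyl-3-(3-methylbut-2-enyl)chroman
Conditions: Pd(OAc)2 (cat.), 2-(di-tert-butylphosphino)-1,1'-binaphthyl (cat.), Cs2CO3, toluene, 80 °C
Reagents that add atoms: none
Why: Intramolecular palladium-catalysed aryl C–O coupling (Buchwald–Hartwig etherification, closure of the six-membered ring C through a seven-membered palladacycle): zerovalent palladium inserts into the C–Br bond, the tertiary alkoxide has no hydrogen on its carbinol carbon for β-hydride elimination, the bulky electron-rich phosphine drives reductive elimination, the hindered trisubstituted prenyl alkene should be too slow for Heck insertion, and no cation arises next to C3 so its configuration holds.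

Step 11
Reactants: 18 7-hydroxycoumarin (umbelliferone)
Product: 19 7-(methoxymethoxy)-2H-chromen-2-one
Conditions: MOMCl, K2CO3, acetone, rt
Reagents that add atoms: chloromethyl methyl ether COCCl
Why: MOM protection of the acidic 7-OH, which removes the only proton of the lactone that would quench the aryllithium and keeps the carbonyl group electrophilic.

Step 12
Reactants: 17 (3R)-7-methoxy-5-(methoxymethoxy)-2,2-dimethyl-3-(3-methylbut-2-enyl)chroman; 19 7-(methoxymethoxy)-2H-chromen-2-one
Product: 23 (E)-3-[2-hydroxy-4-(methoxymethoxy)phenyl]-1-[(3R)-7-methoxy-5-(methoxymethoxy)-2,2-dimethyl-3-(3-methylbut-2-enyl)chroman-6-yl]prop-2-en-1-one, via 6-lithiochroman 20 (not isolated), via lithium chromen-2-olate 21 (not isolated), via Z-enone phenoxide 22 (not isolated)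
Conditions: 17, n-BuLi (1.1 equiv), THF, 0 °C; added to 19 (1.2 equiv) in THF at −78 °C; −78 °C to rt; then AcOH
Reagents that add atoms: none
Why: n-BuLi removes H6 of 17 by directed ortho-metalation, because C6 lies between the chelating O5 MOM acetal and the O7 methoxy group whereas C8 is flanked only by that methoxy group and the non-chelating ring oxygen O1, so aryllithium 20 should form at C6. The hard lithium reagent adds 1,2 (not 1,4) at low temperature to the lactone carbonyl C2 of 19, and the tetrahedral lithium 2-aryl-2H-chromen-2-olate 21 stores the acyl group much as a Weinreb chelate does, which together with the two ortho substituents of the aryl group and the inverse addition guards against a second addition. On warming, 21 expels its own ring-B phenoxide (the pyranone ring opens and no ring is closed) to give Z-enone phenoxide 22, so that the oxygen on C2 of ring B never needs a protecting group. Push-pull conjugation of this ortho phenoxide with the enone (quinone-methide enolate resonance form) lowers the barrier to rotation about the C=C bond, so 22 relaxes to the more stable E isomer, and because O5 is still masked no flavanone closure can drain the basic mixture. The closest known reaction type is the classical addition of arylmagnesium or aryllithium reagents to coumarins, which gives 2-aryl-2H-chromen-2-ols, the hemiketal members of the flavylium and 2-hydroxychalcone network whose stable neutral form is the trans-2-hydroxychalcone. No lasting stereocentre is made, since the hemiketal carbon of 21 is lost again, and C3 is remote from all events.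

Step 13
Reactants: 23 the bis-MOM E-chalcone
Product: 24 (E)-3-(2,4-dihydroxyphenyl)-1-[(3R)-5-hydroxy-7-methoxy-2,2-dimethyl-3-(3-methylbut-2-enyl)chroman-6-yl]prop-2-en-1-one
Conditions: HCl (cat.), MeOH, 40 °C; then aq NaOAc, pH 5 to 6, rt
Reagents that add atoms: none
Why: Acid-catalysed acetal methanolysis (MOM cleavage as used for prenylated chalcones), in which the O5 acetal next to the ketone leaves first with hydrogen-bond assistance, formaldehyde is bound as its dimethyl acetal, and the mild buffer at the end returns any reversibly ring-closed material to the hydrogen-bonded E-chalcone without base that would trigger flavanone closure.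

**Compound list**

1 | 1-bromo-3,5-dimethoxybenzene | COc1cc(Br)cc(OC)c1 | starting material
2 | [(2-bromo-4,6-dimethoxyphenyl)methylidene]dimethylammonium dichlorophosphate | COc1cc(Br)c(C=[N+](C)C)c(OC)c1.[O-]P(=O)(Cl)Cl | intermediate
3 | 2-bromo-4,6-dimethoxybenzaldehyde | COc1cc(Br)c(C=O)c(OC)c1 | intermediate
4 | 2-bromo-6-hydroxy-4-methoxybenzaldehyde | COc1cc(O)c(C=O)c(Br)c1 | intermediate
5 | 2-bromo-4-methoxy-6-(methoxymethoxy)benzaldehyde | COCOc1cc(OC)cc(Br)c1C=O | intermediate
6 | [2-bromo-4-methoxy-6-(methoxymethoxy)phenyl]methanol | COCOc1cc(OC)cc(Br)c1CO | intermediate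
7 | 1-bromo-2-(bromomethyl)-5-methoxy-3-(methoxymethoxy)benzene | COCOc1cc(OC)cc(Br)c1CBr | intermediate
8 | 5-methylhex-4-enoic acid | CC(C)=CCCC(=O)O | starting material
9 | (S)-4-benzyl-1,3-oxazolidin-2-one | O=C1N[C@@H](Cc2ccccc2)CO1 | starting material
10 | 5-methylhex-4-enoic pivalic anhydride | CC(C)=CCCC(=O)OC(=O)C(C)(C)C | intermediate
11 | (S)-4-benzyl-3-(5-methylhex-4-enoyl)-1,3-oxazolidin-2-one | CC(C)=CCCC(=O)N1[C@@H](Cc2ccccc2)COC1=O | intermediate
12 | sodium (Z)-enolate of 11 | CC(C)=CC/C=C(\[O-])N1[C@@H](Cc2ccccc2)COC1=O.[Na+] | intermediate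
13 | (4S)-4-benzyl-3-[(2R)-2-{[2-bromo-4-methoxy-6-(methoxymethoxy)phenyl]methyl}-5-methylhex-4-enoyl]-1,3-oxazolidin-2-one | COCOc1cc(OC)cc(Br)c1C[C@@H](CC=C(C)C)C(=O)N1[C@@H](Cc2ccccc2)COC1=O | intermediate
14 | benzyl (2R)-2-{[2-bromo-4-methoxy-6-(methoxymethoxy)phenyl]methyl}-5-methylhex-4-enoate | COCOc1cc(OC)cc(Br)c1C[C@@H](CC=C(C)C)C(=O)OCc1ccccc1 | intermediate
15 | (3R)-3-{[2-bromo-4-methoxy-6-(methoxymethoxy)phenyl]methyl}-6-methylhept-5-en-2-one | COCOc1cc(OC)cc(Br)c1C[C@@H](CC=C(C)C)C(C)=O | intermediate
16 | (3R)-3-{[2-bromo-4-methoxy-6-(methoxymethoxy)phenyl]methyl}-2,6-dimethylhept-5-en-2-ol | COCOc1cc(OC)cc(Br)c1C[C@@H](CC=C(C)C)C(C)(C)O | intermediate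
17 | (3R)-7-methoxy-5-(methoxymethoxy)-2,2-dimethyl-3-(3-methylbut-2-enyl)chroman | COCOc1cc(OC)cc2c1C[C@@H](CC=C(C)C)C(C)(C)O2 | intermediate
18 | 7-hydroxycoumarin (umbelliferone) | Oc1ccc2ccc(=O)oc2c1 | starting material
19 | 7-(methoxymethoxy)-2H-chromen-2-one | COCOc1ccc2ccc(=O)oc2c1 | intermediate
20 | 6-lithio derivative of 17 | COCOc1c([Li])c(OC)cc2c1C[C@@H](CC=C(C)C)C(C)(C)O2 | intermediate
21 | lithium 2-aryl-7-(methoxymethoxy)-2H-chromen-2-olate (aryl = C6 of 17; both epimers at the hemiketal carbon) | COCOc1ccc2C=CC(O[Li])(Oc2c1)c1c(OC)cc2c(c1OCOC)C[C@@H](CC=C(C)C)C(C)(C)O2 | intermediate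
22 | lithium phenoxide of the (Z)-2-hydroxychalcone | COCOc1ccc(/C=C\C(=O)c2c(OC)cc3c(c2OCOC)C[C@@H](CC=C(C)C)C(C)(C)O3)c(O[Li])c1 | intermediate
23 | (E)-3-[2-hydroxy-4-(methoxymethoxy)phenyl]-1-[(3R)-7-methoxy-5-(methoxymethoxy)-2,2-dimethyl-3-(3-methylbut-2-enyl)chroman-6-yl]prop-2-en-1-one | COCOc1ccc(/C=C/C(=O)c2c(OC)cc3c(c2OCOC)C[C@@H](CC=C(C)C)C(C)(C)O3)c(O)c1 | intermediate
24 | (E)-3-(2,4-dihydroxyphenyl)-1-[(3R)-5-hydroxy-7-methoxy-2,2-dimethyl-3-(3-methylbut-2-enyl)chroman-6-yl]prop-2-en-1-one (CNP0333857.1) | COc1cc2c(c(O)c1C(=O)/C=C/c1ccc(O)cc1O)C[C@@H](CC=C(C)C)C(C)(C)O2 | target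

**Step count and risks**

Total step count: 13.
Longest linear sequence: 11 (steps 1 to 5, 7 to 10, 12, 13).

Steps most likely to fail:

Step 12. Four processes may interfere: partial lithiation at C8, conjugate addition at C4 of the lactone, a second addition to the ring-opened enone, and sluggish Z to E equilibration. The fallback sets out from 17 and builds the enone by aldol chemistry instead of lactone opening.
- The lithiated chroman 20 is quenched with N-methoxy-N-methylacetamide to give the 6-acetylchroman F1, which can be freed at this stage from any material acylated at C8.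
- Commercial 2,4-dihydroxybenzaldehyde is converted with MOMCl and i-Pr2NEt into 2,4-bis(methoxymethoxy)benzaldehyde F2.
- Claisen–Schmidt condensation of the two (KOH, EtOH, rt) fixes the E geometry and gives the tris-MOM chalcone F3.
- Methanolysis under the conditions of step 13 comes back to the route at 24.

Step 10. C–O reductive elimination from the hindered tertiary alkoxide may be slow, so that hydrodebromination or Heck-type insertion into the prenyl alkene takes over. The fallback sets out from 16 and closes ring C without a transition metal, by an aryne cyclisation.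
- Lithium 2,2,6,6-tetramethylpiperidide (3 equiv, THF, −78 °C to rt) forms the alkoxide and removes the acidic hydrogen between Br and OMe.
- Loss of bromide gives the aryne alkoxide F4.
- Its methoxy group polarises the triple bond so that the tethered alkoxide adds at the distal carbon, which is also the only one the tether can reach.
- Protonation of the resulting aryl anion by the amine comes back to the route at 17.
- Lithiation at the other ring position is reversed by proton exchange, and no cation arises next to C3.

Step 13. The acid may close O5 onto the enone (flavanone formation). It may also close the ring-B oxygen onto the ketone without full reversal, add methanol to the prenyl alkene, or let liberated formaldehyde attack the electron-rich rings. The fallback changes the protecting-group plan so that only the most labile acetal has to be removed by acid. It sets out from 18 and 17.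
- 18 is silylated (i-Pr3SiCl, imidazole, DMF) to 7-(triisopropylsilyloxy)coumarin F5.
- F5 is opened by 20 as in step 12 to give the silyl MOM chalcone F6.
- Bu4NF buffered with AcOH (THF, 0 °C) removes the silyl group while O5 is still masked, so that base-induced flavanone closure is impossible. This gives the mono-MOM chalcone F7.
- Brief treatment with pyridinium p-toluenesulfonate in MeOH at 40 °C cleaves the carbonyl-activated O5 acetal and comes back to the route at 24.

Further compounds
F1 | step 12 | 1-[(3R)-7-methoxy-5-(methoxymethoxy)-2,2-dimethyl-3-(3-methylbut-2-enyl)chroman-6-yl]ethanone | COCOc1c(C(C)=O)c(OC)cc2c1C[C@@H](CC=C(C)C)C(C)(C)O2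
F2 | step 12 | 2,4-bis(methoxymethoxy)benzaldehyde | COCOc1ccc(C=O)c(OCOC)c1
F3 | step 12 | (E)-3-[2,4-bis(methoxymethoxy)phenyl]-1-[(3R)-7-methoxy-5-(methoxymethoxy)-2,2-dimethyl-3-(3-methylbut-2-enyl)chroman-6-yl]prop-2-en-1-one | COCOc1ccc(/C=C/C(=O)c2c(OC)cc3c(c2OCOC)C[C@@H](CC=C(C)C)C(C)(C)O3)c(OCOC)c1
F4 | step 10 | lithium alkoxide of the aryne formed from 16 by loss of HBr (transient) | COC1=CC(OCOC)=C(C[C@@H](CC=C(C)C)C(C)(C)O[Li])C#C1
F5 | step 13 | 7-(triisopropylsilyloxy)-2H-chromen-2-one | CC(C)[Si](Oc1ccc2ccc(=O)oc2c1)(C(C)C)C(C)C
F6 | step 13 | (E)-3-[2-hydroxy-4-(triisopropylsilyloxy)phenyl]-1-[(3R)-7-methoxy-5-(methoxymethoxy)-2,2-dimethyl-3-(3-methylbut-2-enyl)chroman-6-yl]prop-2-en-1-one | COCOc1c(C(=O)/C=C/c2ccc(O[Si](C(C)C)(C(C)C)C(C)C)cc2O)c(OC)cc2c1C[C@@H](CC=C(C)C)C(C)(C)O2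
F7 | step 13 | (E)-3-(2,4-dihydroxyphenyl)-1-[(3R)-7-methoxy-5-(methoxymethoxy)-2,2-dimethyl-3-(3-methylbut-2-enyl)chroman-6-yl]prop-2-en-1-one | COCOc1c(C(=O)/C=C/c2ccc(O)cc2O)c(OC)cc2c1C[C@@H](CC=C(C)C)C(C)(C)O2
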